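**Assumption:** germacrone and angelic acid are bought. Eudesmane/eremophilane numbering is used. α/β refer to the usual drawing (ring A left, C10 above C5, α behind the plane); in this drawing every ring substituent of the target is α.

## Retrosynthetic overview
1. Target 22 comes from angeloylation of C3–OH, double methyl ester formation, and Ru-BINAP hydrogenation of a 2-substituted acrylic acid, which sets C11. Both carboxyl groups are the natural methyl groups C12 and C15, oxidised after the skeleton is built.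
2. C15–OH comes from C–H silylation directed by C3–OH. The 6-en-8-one and the acrylic unit come from the isopropylidene ketone.
3. C3–OH, C4–H and the C5 methyl arise in one step from epoxide 4 by a 1,2-H shift followed by a 1,2-CH3 shift (eudesmyl to eremophilyl).
4. The decalin arises by proton-triggered transannular C5–C10 closure of achiral germacrone 1 under a chiral acid.
5. Ring order: the ten-membered ring is already present in 1, and rings A and B form together in step 1. No other carbocycle is made.

## Route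

**Step 1**
Reactants: 1 germacrone
Product: 2 (5S,10S)-eudesma-3,7(11)-dien-8-one
Conditions: (S,S)-IDPi Brønsted acid (confined BINOL-derived N-triflyl imidodiphosphorimidate, 2 mol%; the antipode is used if a test run shows the opposite sense), toluene, −40 °C
Reagents that add atoms: none
Why: Proposed new method: protonation of the strained C1=C10 E-alkene of the chair–chair conformer while C5 of the C4=C5 alkene attacks C10 is the germacrene-to-eudesmyl-cation closure (known in racemic form for germacrone and costunolide with achiral acids) and can give only the trans-decalin, the two planar-chiral conformers of achiral 1 interconvert fast so the confined chiral anion can select one of them (dynamic kinetic resolution, closest known type: IDPi-catalysed asymmetric proton-initiated cation–olefin cyclisation), and the anion then removes H-3 from the C4 cation to give the 3-ene, which sets H-5 β and 10-CH3 α.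

**Step 2**
Reactants: 2 (5S,10S)-eudesma-3,7(11)-dien-8-one
Product: 4 (3R,4S,5S,10S)-3α,4α-epoxyeudesm-7(11)-en-8-one, via bromohydrin 3 (not isolated)
Conditions: NBS, acetone/H2O 4:1, 0 °C; then K2CO3, MeOH, rt (one pot)
Reagents that add atoms: water, O; N-bromosuccinimide, O=C1CCC(=O)N1Br (its bromine stays only in 3)
Why: Bromohydrin formation and base closure (two inversions): Br+ adds to the electron-rich 3-ene on the open β face, water opens the bromonium ion at tertiary C4 in the trans-diaxial sense from the α face, and carbonate then closes the α-epoxide, which lies on the face of the angular methyl that a peracid would not reach, while the conjugated 7(11)-alkene is too electron-poor to react.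

**Step 3**
Reactants: 4 (3R,4S,5S,10S)-3α,4α-epoxyeudesm-7(11)-en-8-one
Product: 7 (3R,4S,5S)-3α-hydroxyeremophila-7(11),9-dien-8-one, via silyl dienol ether 5 (not isolated), via O-silyl dienone 6 (not isolated)
Conditions: LiN(iPr)2, Me3SiCl, THF, −78 °C; solvent switch; Me3SiOTf (10 mol%), CH2Cl2, −78 to −40 °C; 1 M HCl, THF, 0 °C
Reagents that add atoms: chlorotrimethylsilane, C[Si](C)(C)Cl (its silyl group stays only in 5 and 6)
Why: Proposed new method: silylation of the epoxide oxygen breaks the tertiary C4–O bond, whose α-axial orientation is antiperiplanar to H-5β, which in turn is antiperiplanar to the α-axial 10-methyl group, so H-5 moves to C4 and CH3 moves to C5 (the eudesmyl-to-eremophilyl shifts of the biosynthesis, each with inversion, which sets H-4 β, C15 α and 5-CH3 α and keeps C3–O α), and the kinetically formed 8-siloxy-8-ene pushes the methyl shift because the C10 cation it leaves is simply the O-silylated 9-en-8-one, which returns Me3Si+ to the catalytic cycle; closest known types are Westphalen and backbone rearrangements of steroid and decalin epoxides, the acid-induced eudesmane-epoxide-to-eremophilane methyl shift and the vinylogous semipinacol rearrangement.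

**Step 4**
Reactants: 7 (3R,4S,5S)-3α-hydroxyeremophila-7(11),9-dien-8-one
Product: 8 (3R,4S,5R,10S)-3α-hydroxy-10αH-eremophil-7(11)-en-8-one
Conditions: H2 (1 atm), 10% Pd/C, EtOH, trace KOH, rt
Reagents that add atoms: none
Why: Heterogeneous hydrogenation of an angular-methyl octalone: the tetrasubstituted 7(11)-alkene is inert under one atmosphere, and as with 4-en-3-one steroids in basic ethanol and the 4,5-dimethyl octalones used for fukinone-type targets hydrogen reaches C10 from the face that carries the angular methyl, which sets H-10 α and gives the cis-decalin.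

**Step 5**
Reactants: 8 (3R,4S,5R,10S)-3α-hydroxy-10αH-eremophil-7(11)-en-8-one
Product: 11 (3R,4R,5R,10S)-3α,15-dihydroxy-10αH-eremophil-7(11)-en-8-one, via hydridosilyl ether 9 (not isolated), via oxasilolane 10 (not isolated)
Conditions: Et2SiHCl, Et3N, CH2Cl2, 0 °C; [Ir(cod)OMe]2 (2 mol%), 3,4,7,8-Me4phen (4.5 mol%), norbornene, THF, 100 °C; H2O2, KHCO3, THF/MeOH, 50 °C
Reagents that add atoms: hydrogen peroxide, OO; chlorodiethylsilane, CC[SiH](Cl)CC (its silicon stays only in 9 and 10)
Why: Hydroxyl-directed iridium-catalysed γ-C–H silylation followed by Tamao–Fleming oxidation (Hartwig 1,3-diol synthesis): the tethered Si–H can reach only one primary γ-C–H bond, that of C15, which is cis to the C3 oxygen so that a cis-fused five-membered oxasilolane forms, no stereocentre is touched, and the only carbonyl is a hindered tetrasubstituted enone that an alkoxydiethylsilane attacks slowly.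

**Step 6**
Reactants: 11 (3R,4R,5R,10S)-3α,15-dihydroxy-10αH-eremophil-7(11)-en-8-one
Product: 14 (3R,4R,5S,10S)-3α,15-dihydroxy-10αH-eremophila-6,11-dien-8-one, via tris-silyl dienol ether 12 (not isolated), via bis-silyl dienone 13 (not isolated)
Conditions: Me3SiOTf (3.5 equiv), Et3N, CH2Cl2, 0 °C to rt; Pd(OAc)2 (1.1 equiv), MeCN, rt; 1 M HCl, THF
Reagents that add atoms: trimethylsilyl triflate, C[Si](C)(C)OS(=O)(=O)C(F)(F)F (its silyl groups stay only in 12 and 13)
Why: Saegusa–Ito dehydrogenation: equilibrating silylation removes a γ-proton as with pulegone to give the fully substituted 8-siloxy-7,11-diene (both hydroxyls are masked in passing), the divalent palladium enolate bound at C7 has its only ring β-hydrogens at C6 and loses one of them to give the 6-en-8-one plus zerovalent palladium, and the isopropenyl group stays as the handle for C12.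

**Step 7**
Reactants: 14 (3R,4R,5S,10S)-3α,15-dihydroxy-10αH-eremophila-6,11-dien-8-one
Product: 15 3α,12,15-trihydroxy-10αH-eremophila-6,11(13)-dien-8-one
Conditions: SeO2 (30 mol%), t-BuOOH, CH2Cl2, 0 °C to rt
Reagents that add atoms: tert-butyl hydroperoxide, CC(C)(C)OO
Why: Sharpless–Umbreit allylic hydroxylation (ene reaction then [2,3]-sigmatropic shift): the isopropenyl methyl carries the only allylic hydrogens in the molecule because C5 is quaternary, and the mild catalytic conditions avoid oxidation next to the ketone at C9.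

**Step 8**
Reactants: 15 3α,12,15-trihydroxy-10αH-eremophila-6,11(13)-dien-8-one
Product: 17 3α-hydroxy-8-oxo-10αH-eremophila-6,11(13)-diene-12,15-dioic acid, via dialdehyde 16 (not isolated)
Conditions: TEMPO (20 mol%), PhI(OAc)2 (2.2 equiv), CH2Cl2, rt; then NaClO2, NaH2PO4, 2-methyl-2-butene, t-BuOH/H2O, 0 °C
Reagents that add atoms: sodium chlorite, [Na+].[O-]Cl=O
Why: TEMPO/PhI(OAc)2 oxidation followed by Pinnick oxidation: the oxoammonium salt takes the two primary alcohols and leaves the hindered secondary C3 alcohol, chlorite then converts both aldehydes into acids without touching the alkenes because 2-methyl-2-butene traps HOCl, and C4 keeps its configuration since C15 already sits in the favoured equatorial position.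

**Step 9**
Reactants: 17 3α-hydroxy-8-oxo-10αH-eremophila-6,11(13)-diene-12,15-dioic acid
Product: 18 (11S)-3α-hydroxy-8-oxo-10αH-eremophil-6-ene-12,15-dioic acid
Conditions: Ru(OAc)2[(S)-BINAP] (1 mol%), H2 (100 atm), MeOH, 0 °C
Reagents that add atoms: none
Why: Noyori carboxylate-directed asymmetric hydrogenation: only the 2-substituted acrylic acid unit binds ruthenium next to its alkene, so the trisubstituted enone alkene is left alone, and the (S)-BINAP complex delivers H2 to the face that gives the S centre at C11, the same sense as in the conversion of 2-arylacrylic acids into (S)-2-arylpropionic acids.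

**Step 10**
Reactants: 18 (11S)-3α-hydroxy-8-oxo-10αH-eremophil-6-ene-12,15-dioic acid
Product: 19 dimethyl (11S)-3α-hydroxy-8-oxo-10αH-eremophil-6-ene-12,15-dioate
Conditions: Me3SiCHN2 (2.2 equiv), toluene/MeOH 4:1, 0 °C
Reagents that add atoms: (trimethylsilyl)diazomethane, C[Si](C)(C)C=[N+]=[N-]
Why: Neutral methylation of both carboxylic acids by the diazoalkane (protonation then SN2 on the methyldiazonium ion), chosen because base-free conditions cannot epimerise C11 or C4 or eliminate the β-hydroxy group.

**Step 11**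
Reactants: 19 dimethyl (11S)-3α-hydroxy-8-oxo-10αH-eremophil-6-ene-12,15-dioate; 20 angelic acid
Product: 22 CNP0265265.1 (dimethyl (3R,4S,5S,10S,11S)-3-angeloyloxy-8-oxoeremophil-6-ene-12,15-dioate), via mixed anhydride 21 (not isolated)
Conditions: 20, 2,4,6-trichlorobenzoyl chloride, Et3N, toluene, rt; then 19, 80 °C
Reagents that add atoms: 2,4,6-trichlorobenzoyl chloride, O=C(Cl)c1c(Cl)cc(Cl)cc1Cl (its atoms stay only in 21)
Why: Yamaguchi-type mixed anhydride esterification: the hindered trichlorobenzoyl carbonyl directs the C3 alcohol to the angeloyl carbonyl, this DMAP-free protocol is the standard way to make angelates without Z to E isomerisation, and triethylamine is too weak to epimerise C11 or trigger β-elimination, so no stereocentre changes.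

## Compound list
1 | germacrone ((1(10)E,4E)-germacra-1(10),4,7(11)-trien-8-one; achiral) | C/C1=C\CC/C(C)=C/CC(=C(C)C)C(=O)C1 | starting material
2 | (5S,10S)-eudesma-3,7(11)-dien-8-one (trans-decalin; H-5 β; 10-CH3 α) | CC1=CCC[C@@]2(C)CC(=O)C(=C(C)C)C[C@H]12 | intermediate
3 | 3β-bromo-4α-hydroxy-5βH-eudesm-7(11)-en-8-one (10-CH3 α) | C[C@@]1(O)[C@@H](Br)CC[C@@]2(C)CC(=O)C(=C(C)C)C[C@H]12 | intermediate
4 | (3R,4S,5S,10S)-3α,4α-epoxyeudesm-7(11)-en-8-one | C[C@@]12O[C@@H]1CC[C@@]3(C)CC(=O)C(=C(C)C)C[C@H]23 | intermediate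
5 | 3α,4α-epoxy-8-(trimethylsilyloxy)eudesma-7(11),8-diene | C[C@@]12O[C@@H]1CC[C@@]3(C)C=C(O[Si](C)(C)C)C(=C(C)C)C[C@H]23 | intermediate
6 | 3α-(trimethylsilyloxy)eremophila-7(11),9-dien-8-one | C[Si](C)(C)O[C@@H]1CCC2=CC(=O)C(=C(C)C)C[C@@]2(C)[C@@H]1C | intermediate
7 | (3R,4S,5S)-3α-hydroxyeremophila-7(11),9-dien-8-one (4-CH3 and 5-CH3 α) | O[C@@H]1CCC2=CC(=O)C(=C(C)C)C[C@@]2(C)[C@@H]1C | intermediate
8 | (3R,4S,5R,10S)-3α-hydroxy-10αH-eremophil-7(11)-en-8-one (cis-decalin) | O[C@@H]1CC[C@H]2CC(=O)C(=C(C)C)C[C@@]2(C)[C@@H]1C | intermediate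
9 | 3-O-(diethylsilyl) ether of 8 | CC[SiH](CC)O[C@@H]1CC[C@H]2CC(=O)C(=C(C)C)C[C@@]2(C)[C@@H]1C | intermediate
10 | 3-O,15-C-(diethylsilanediyl) derivative of 8 (cis-fused 1,2-oxasilolane) | O1[C@@H]2CC[C@H]3CC(=O)C(=C(C)C)C[C@@]3(C)[C@@H]2C[Si]1(CC)CC | intermediate
11 | (3R,4R,5R,10S)-3α,15-dihydroxy-10αH-eremophil-7(11)-en-8-one | O[C@@H]1CC[C@H]2CC(=O)C(=C(C)C)C[C@@]2(C)[C@@H]1CO | intermediate
12 | 3α,8,15-tris(trimethylsilyloxy)-10αH-eremophila-7,11-diene | C[Si](C)(C)O[C@@H]1CC[C@H]2CC(O[Si](C)(C)C)=C(C(C)=C)C[C@@]2(C)[C@@H]1CO[Si](C)(C)C | intermediate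
13 | 3α,15-bis(trimethylsilyloxy)-10αH-eremophila-6,11-dien-8-one | C[Si](C)(C)O[C@@H]1CC[C@H]2CC(=O)C(C(C)=C)=C[C@@]2(C)[C@@H]1CO[Si](C)(C)C | intermediate
14 | (3R,4R,5S,10S)-3α,15-dihydroxy-10αH-eremophila-6,11-dien-8-one | O[C@@H]1CC[C@H]2CC(=O)C(C(C)=C)=C[C@@]2(C)[C@@H]1CO | intermediate
15 | 3α,12,15-trihydroxy-10αH-eremophila-6,11(13)-dien-8-one | O[C@@H]1CC[C@H]2CC(=O)C(C(=C)CO)=C[C@@]2(C)[C@@H]1CO | intermediate
16 | 3α-hydroxy-8-oxo-10αH-eremophila-6,11(13)-diene-12,15-dial | O[C@@H]1CC[C@H]2CC(=O)C(C(=C)C=O)=C[C@@]2(C)[C@@H]1C=O | intermediate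
17 | 3α-hydroxy-8-oxo-10αH-eremophila-6,11(13)-diene-12,15-dioic acid | O[C@@H]1CC[C@H]2CC(=O)C(C(=C)C(O)=O)=C[C@@]2(C)[C@@H]1C(O)=O | intermediate
18 | (11S)-3α-hydroxy-8-oxo-10αH-eremophil-6-ene-12,15-dioic acid | O[C@@H]1CC[C@H]2CC(=O)C([C@H](C)C(O)=O)=C[C@@]2(C)[C@@H]1C(O)=O | intermediate
19 | dimethyl (11S)-3α-hydroxy-8-oxo-10αH-eremophil-6-ene-12,15-dioate | O[C@@H]1CC[C@H]2CC(=O)C([C@H](C)C(=O)OC)=C[C@@]2(C)[C@@H]1C(=O)OC | intermediate
20 | angelic acid ((Z)-2-methylbut-2-enoic acid) | C/C=C(/C)C(O)=O | starting material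
21 | angelic 2,4,6-trichlorobenzoic anhydride | C/C=C(/C)C(=O)OC(=O)c1c(Cl)cc(Cl)cc1Cl | intermediate
22 | CNP0265265.1, dimethyl (3R,4S,5S,10S,11S)-3-angeloyloxy-8-oxoeremophil-6-ene-12,15-dioate | C/C=C(/C)C(=O)O[C@@H]1CC[C@H]2CC(=O)C([C@H](C)C(=O)OC)=C[C@@]2(C)[C@@H]1C(=O)OC | target

**Total step count:** 11. **Longest linear sequence:** 11 (1 to 22).

## Steps most likely to fail

**Step 1** (enantioselectivity and 3-ene regioselectivity of the closure). The fallback sets out from 1. The closure is run with an achiral acid (TsOH·H2O, CH2Cl2, 0 °C), which is known chemistry. Asymmetric catalysis is replaced by resolution: preparative chiral SFC separates 2 from its antipode (5R,10R)-eudesma-3,7(11)-dien-8-one F1. The route is rejoined at 2.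

**Step 3** (the H-3 shift to the 3-ketone, or loss of H-6 after the first shift, may beat the methyl shift). The fallback sets out from 2 and changes the initiating group.
- Woodward cis-hydroxylation (I2, AgOAc, wet AcOH) starts with iodonium on the β face. It ends with both oxygens on the α face as 3α-acetoxy-4α-hydroxy-5βH-eudesm-7(11)-en-8-one F2.
- K2CO3 in MeOH gives 3α,4α-dihydroxy-5βH-eudesm-7(11)-en-8-one F3.
- SO2Cl2 and Et3N at −78 °C close the 3α,4α-cyclic sulfate F4.
- F4 ionises only at tertiary C4 when warmed with BF3·OEt2. The sulfate left on C3 is too electron-poor to let H-3 migrate, so the same antiperiplanar H and CH3 shifts give the 3-O-hydrogen sulfate of 7 F5.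
- Aqueous H2SO4 in THF cleaves F5, and the route is rejoined at 7.

**Step 5** (the enone may be hydrosilylated under iridium catalysis). The fallback sets out from 8 and takes the carbonyl out of play.
- NaBH4 with CeCl3·7H2O in MeOH gives 10αH-eremophil-7(11)-ene-3α,8β-diol F6. The C8 configuration is immaterial.
- Et2SiH2 with [Ir(cod)OMe]2 gives its bis(diethylsilyl) ether F7.
- The same iridium/Me4phen/norbornene conditions close the C3/C15 oxasilolane that still carries the 8-O-diethylsilyl group F8.
- H2O2 with KHCO3 gives 10αH-eremophil-7(11)-ene-3α,8β,15-triol F9.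
- MnO2 in CH2Cl2 oxidises only the allylic C8 alcohol, and the route is rejoined at 11.

## Further compounds
F1 | step 1 | (5R,10R)-eudesma-3,7(11)-dien-8-one | CC1=CCC[C@]2(C)CC(=O)C(=C(C)C)C[C@@H]12
F2 | step 3 | 3α-acetoxy-4α-hydroxy-5βH-eudesm-7(11)-en-8-one | C[C@@]1(O)[C@H](OC(C)=O)CC[C@@]2(C)CC(=O)C(=C(C)C)C[C@H]12
F3 | step 3 | 3α,4α-dihydroxy-5βH-eudesm-7(11)-en-8-one | C[C@@]1(O)[C@H](O)CC[C@@]2(C)CC(=O)C(=C(C)C)C[C@H]12
F4 | step 3 | 3α,4α-cyclic sulfate of F3 | C[C@@]12OS(=O)(=O)O[C@@H]1CC[C@@]3(C)CC(=O)C(=C(C)C)C[C@H]23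
F5 | step 3 | 3-O-hydrogen sulfate of 7 | OS(=O)(=O)O[C@@H]1CCC2=CC(=O)C(=C(C)C)C[C@@]2(C)[C@@H]1C
F6 | step 5 | 10αH-eremophil-7(11)-ene-3α,8β-diol | O[C@@H]1CC[C@H]2C[C@@H](O)C(=C(C)C)C[C@@]2(C)[C@@H]1C
F7 | step 5 | 3,8-bis-O-(diethylsilyl) ether of F6 | CC[SiH](CC)O[C@@H]1CC[C@H]2C[C@@H](O[SiH](CC)CC)C(=C(C)C)C[C@@]2(C)[C@@H]1C
F8 | step 5 | C3/C15 oxasilolane carrying the 8-O-diethylsilyl group | O1[C@@H]2CC[C@H]3C[C@@H](O[SiH](CC)CC)C(=C(C)C)C[C@@]3(C)[C@@H]2C[Si]1(CC)CC
F9 | step 5 | 10αH-eremophil-7(11)-ene-3α,8β,15-triol | O[C@@H]1CC[C@H]2C[C@@H](O)C(=C(C)C)C[C@@]2(C)[C@@H]1CO
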